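## Retrosynthetic overview

1. Target 19 comes from meso anhydride 18 by methanolysis of one of its two enantiotopic carbonyls. This sets the absolute configuration of all four centres last, in one operation.
2. 18 comes from diacid 17, and 17 from cyclobutane 16 carried on naphthalene-1,8-diol. The four-membered ring is cut twice. C3–C4 joins two enoate β-carbons (both electrophilic) after one-electron reduction. C1–C2 joins two enolate α-carbons (both nucleophilic) by two-electron oxidation in the same flask.
3. Bis-enoate 14 comes from two molecules of acid 12 and template 13. Acid 12 comes from 6-ethylpyranone 6 and ethyl glyoxylate 7 (vinylogous aldol, then E1cB).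
4. 6 comes from ethyl 2-methylacetoacetate 1 and methyl propanoate 2 (dianion acylation, lactonisation, O-methylation).
5. Ring order: the pyranone ring (step 1), the eleven-membered ring and then the cyclobutane (step 6), the anhydride ring (step 8, opened in step 9).

Assumption: on 18, quinidine is taken to show the same sense of induction as on the parent cis-fused bicyclic succinic anhydrides (the acid is left on the carbon that becomes C1 of 19); if the assay shows the opposite sense, quinine replaces it.

## Route

Step 1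
Reactants: 1 ethyl 2-methyl-3-oxobutanoate; 2 methyl propanoate
Product: 5 6-ethyl-4-hydroxy-3-methyl-2H-pyran-2-one, via dilithium dianion 3 (not isolated), via dioxo ester 4 (not isolated)
Conditions: 1 (2 equiv), LiN(i-Pr)2 (4 equiv), THF, −78 to 0 °C; 2 (1 equiv), 0 °C; AcOH; crude 4, DBU, toluene, reflux
Reagents that add atoms: none
Why: γ-Acylation of the β-keto ester dianion (Claisen-type condensation) gives the 3,5-dioxo ester, whose C5 enol closes onto the ester under DBU (enol lactonisation) to give the 4-hydroxy-2-pyranone, and no stereocentre remains.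

Step 2
Reactants: 5 6-ethyl-4-hydroxy-3-methyl-2H-pyran-2-one
Product: 6 6-ethyl-4-methoxy-3-methyl-2H-pyran-2-one
Conditions: Me2SO4, K2CO3, acetone, reflux
Reagents that add atoms: dimethyl sulfate, COS(=O)(=O)OC
Why: Williamson-type O-alkylation of the vinylogous acid with a hard methylating agent gives mainly the 4-methoxy-2-pyranone rather than the 2-methoxy-4-pyranone.

Step 3
Reactants: 6 6-ethyl-4-methoxy-3-methyl-2H-pyran-2-one; 7 ethyl glyoxylate
Product: 11 ethyl (E)-3-(4-methoxy-3-methyl-2-oxo-2H-pyran-6-yl)but-2-enoate, via lithium dienolate 8 (not isolated), via lithium aldolate 9 (not isolated), via acetoxy ester 10 (not isolated)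
Conditions: LiN(i-Pr)2 (1.1 equiv), THF, −78 °C; 7 (freshly distilled, 1.5 equiv), −78 °C; Ac2O (2 equiv), −78 °C to rt; DBU (2.5 equiv), rt
Reagents that add atoms: none
Why: A vinylogous aldol addition of the C6-α carbanion (C3 is blocked by methyl) to the aldehyde is followed by E1cB loss of acetate through the same pyranone-stabilised carbanion, which gives the thermodynamic E alkene with the ester trans to the pyranone.

Step 4
Reactants: 11 ethyl (E)-3-(4-methoxy-3-methyl-2-oxo-2H-pyran-6-yl)but-2-enoate
Product: 12 (E)-3-(4-methoxy-3-methyl-2-oxo-2H-pyran-6-yl)but-2-enoic acid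
Conditions: LiOH (1.5 equiv), THF/H2O 3:1, 0 °C to rt; 1 M HCl
Reagents that add atoms: lithium hydroxide, [Li+].[OH-]
Why: Saponification of the unhindered ethyl ester is faster than attack on the 4-methoxypyranone (a vinylogous carbonate), any ring-opened material recloses on acidification, and the alkene geometry is kept.

Step 5
Reactants: 12 (E)-3-(4-methoxy-3-methyl-2-oxo-2H-pyran-6-yl)but-2-enoic acid (2.2 equiv); 13 naphthalene-1,8-diol
Product: 14 naphthalene-1,8-diyl bis[(E)-3-(4-methoxy-3-methyl-2-oxo-2H-pyran-6-yl)but-2-enoate]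
Conditions: DCC (2.3 equiv), DMAP (0.2 equiv), CH2Cl2, 0 °C to rt
Reagents that add atoms: none
Why: Double Steglich esterification places the two enoate chains on the peri oxygens, where they stack face to face and head to head.

Step 6
Reactants: 14 naphthalene-1,8-diyl bis[(E)-3-(4-methoxy-3-methyl-2-oxo-2H-pyran-6-yl)but-2-enoate]
Product: 16 naphthalene-1,8-diyl (1R,2S,3R,4S)-3,4-dimethyl-3,4-bis(4-methoxy-3-methyl-2-oxo-2H-pyran-6-yl)cyclobutane-1,2-dicarboxylate (meso; both pyranones on one face; both methyls plus both carboxyl carbons on the other), via bis-samarium enolate 15 (not isolated)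
Conditions: SmI2 (2.2 equiv), HMPA (8 equiv), THF, 0.005 M, −78 °C, slow addition of 14, no proton source; then I2 (1.1 equiv), −78 to 0 °C
Reagents that add atoms: none
Why: Proposed new method: each pyranonyl enoate takes one electron from SmI2–HMPA to give an oxygen-bound trivalent samarium radical anion whose spin sits on the tertiary, pyranone-stabilised β-carbon (homoenolate-type reactivity where an enoate is normally electrophilic); the peri template holds the two stacked β-carbons about 3.5 Å apart in a mirror-related arrangement, so they combine Re on Si to the meso C3–C4 bond (pyranones syn, methyls syn); without a proton source the product stays as bis-enolate 15, in which both carbonyls are masked so that no Dieckmann reaction can occur; iodine then removes two electrons and joins the two normally nucleophilic α-carbons (C1–C2), cis to each other as the nine-membered dilactone demands and on the face away from the pyranones, helped by the Thorpe–Ingold effect of two quaternary carbons; the closest known reaction types are the SmI2–HMPA hydrodimerisation of β,β-disubstituted acrylates, the cyclisation of adipate bis-enolates to cyclobutane-1,2-dicarboxylates with I2 or CuCl2, and the syn head-to-head cyclobutanes that this template gives from cinnamates.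

Step 7
Reactants: 16 naphthalene-1,8-diyl (1R,2S,3R,4S)-3,4-dimethyl-3,4-bis(4-methoxy-3-methyl-2-oxo-2H-pyran-6-yl)cyclobutane-1,2-dicarboxylate
Product: 17 (1R,2S,3R,4S)-3,4-dimethyl-3,4-bis(4-methoxy-3-methyl-2-oxo-2H-pyran-6-yl)cyclobutane-1,2-dicarboxylic acid (meso)
Conditions: LiOH (4 equiv), THF/H2O 3:1, 0 °C, 1 h; 1 M HCl
Reagents that add atoms: lithium hydroxide, [Li+].[OH-]
Why: Saponification of the two activated aryl esters, the second one helped by the neighbouring cis carboxylate, outruns attack on the pyranones at 0 °C and leaves all four centres untouched.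

Step 8
Reactants: 17 (1R,2S,3R,4S)-3,4-dimethyl-3,4-bis(4-methoxy-3-methyl-2-oxo-2H-pyran-6-yl)cyclobutane-1,2-dicarboxylic acid
Product: 18 (1R,5S,6R,7S)-6,7-dimethyl-6,7-bis(4-methoxy-3-methyl-2-oxo-2H-pyran-6-yl)-3-oxabicyclo[3.2.0]heptane-2,4-dione (meso; pyranones exo; methyls endo)
Conditions: (CF3CO)2O (1.5 equiv), CH2Cl2, 0 °C to rt
Reagents that add atoms: none
Why: Dehydrative cyclisation through the mixed trifluoroacetic anhydride closes the five-membered ring, which only the cis diacid can do, and it runs at a temperature that spares the strained hexasubstituted C3–C4 bond.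

Step 9
Reactants: 18 (1R,5S,6R,7S)-6,7-dimethyl-6,7-bis(4-methoxy-3-methyl-2-oxo-2H-pyran-6-yl)-3-oxabicyclo[3.2.0]heptane-2,4-dione
Product: 19 (1S,2R,3S,4R)-2-(methoxycarbonyl)-3,4-dimethyl-3,4-bis(4-methoxy-3-methyl-2-oxo-2H-pyran-6-yl)cyclobutane-1-carboxylic acid
Conditions: quinidine (1.1 equiv), MeOH (3 equiv), toluene, −55 °C, 72 h; 1 M HCl wash
Reagents that add atoms: methanol, CO
Why: In this cinchona-alkaloid-mediated desymmetrising alcoholysis of a meso anhydride, quinidine acts as a chiral general base and delivers methanol to the enantiotopic carbonyl C2 on bridgehead C1, which fixes the absolute configuration of all four existing centres at once without touching any of them.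

## Compound list

1 | ethyl 2-methyl-3-oxobutanoate (racemic) | CCOC(=O)C(C)C(C)=O | starting material
2 | methyl propanoate | CCC(=O)OC | starting material
3 | dilithium dianion of 1 (1-ethoxy-2-methylbuta-1,3-diene-1,3-diolate) | C=C(O[Li])C(C)=C(O[Li])OCC | intermediate
4 | ethyl 2-methyl-3,5-dioxoheptanoate | CCC(=O)CC(=O)C(C)C(=O)OCC | intermediate
5 | 6-ethyl-4-hydroxy-3-methyl-2H-pyran-2-one | CCc1cc(O)c(C)c(=O)o1 | intermediate
6 | 6-ethyl-4-methoxy-3-methyl-2H-pyran-2-one | CCc1cc(OC)c(C)c(=O)o1 | intermediate
7 | ethyl glyoxylate | CCOC(=O)C=O | starting material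
8 | lithium 6-ethylidene-4-methoxy-3-methyl-6H-pyran-2-olate (dienolate of 6) | CC=C1C=C(OC)C(C)=C(O[Li])O1 | intermediate
9 | lithium alkoxide of ethyl 2-hydroxy-3-(4-methoxy-3-methyl-2-oxo-2H-pyran-6-yl)butanoate (diastereomer mixture) | CCOC(=O)C(O[Li])C(C)c1cc(OC)c(C)c(=O)o1 | intermediate
10 | ethyl 2-acetoxy-3-(4-methoxy-3-methyl-2-oxo-2H-pyran-6-yl)butanoate (diastereomer mixture) | CCOC(=O)C(OC(C)=O)C(C)c1cc(OC)c(C)c(=O)o1 | intermediate
11 | ethyl (E)-3-(4-methoxy-3-methyl-2-oxo-2H-pyran-6-yl)but-2-enoate | CCOC(=O)/C=C(\C)c1cc(OC)c(C)c(=O)o1 | intermediate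
12 | (E)-3-(4-methoxy-3-methyl-2-oxo-2H-pyran-6-yl)but-2-enoic acid | OC(=O)/C=C(\C)c1cc(OC)c(C)c(=O)o1 | intermediate
13 | naphthalene-1,8-diol | Oc1cccc2cccc(O)c12 | starting material
14 | naphthalene-1,8-diyl bis[(E)-3-(4-methoxy-3-methyl-2-oxo-2H-pyran-6-yl)but-2-enoate] | O=C(/C=C(\C)c1cc(OC)c(C)c(=O)o1)Oc1cccc2cccc(OC(=O)/C=C(\C)c3cc(OC)c(C)c(=O)o3)c12 | intermediate
15 | bis(diiodosamarium) bis-enolate of the eleven-membered meso (3R,4S) hydrodimer | I[Sm](I)OC1=C[C@@](C)(c2cc(OC)c(C)c(=O)o2)[C@@](C)(c2cc(OC)c(C)c(=O)o2)C=C(O[Sm](I)I)Oc2cccc3cccc(O1)c23 | intermediate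
16 | naphthalene-1,8-diyl (1R,2S,3R,4S)-3,4-dimethyl-3,4-bis(4-methoxy-3-methyl-2-oxo-2H-pyran-6-yl)cyclobutane-1,2-dicarboxylate (meso) | O=C1Oc2cccc3cccc(OC(=O)[C@@H]4[C@H]1[C@@](C)(c1cc(OC)c(C)c(=O)o1)[C@@]4(C)c1cc(OC)c(C)c(=O)o1)c23 | intermediate
17 | (1R,2S,3R,4S)-3,4-dimethyl-3,4-bis(4-methoxy-3-methyl-2-oxo-2H-pyran-6-yl)cyclobutane-1,2-dicarboxylic acid (meso) | OC(=O)[C@@H]1[C@H](C(=O)O)[C@@](C)(c2cc(OC)c(C)c(=O)o2)[C@@]1(C)c1cc(OC)c(C)c(=O)o1 | intermediate
18 | (1R,5S,6R,7S)-6,7-dimethyl-6,7-bis(4-methoxy-3-methyl-2-oxo-2H-pyran-6-yl)-3-oxabicyclo[3.2.0]heptane-2,4-dione (meso) | O=C1OC(=O)[C@@H]2[C@H]1[C@@](C)(c1cc(OC)c(C)c(=O)o1)[C@@]2(C)c1cc(OC)c(C)c(=O)o1 | intermediate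
19 | (1S,2R,3S,4R)-2-(methoxycarbonyl)-3,4-dimethyl-3,4-bis(4-methoxy-3-methyl-2-oxo-2H-pyran-6-yl)cyclobutane-1-carboxylic acid | COC(=O)[C@@H]1[C@H](C(=O)O)[C@@](C)(c2cc(OC)c(C)c(=O)o2)[C@@]1(C)c1cc(OC)c(C)c(=O)o1 | target

## Step count and risks

Total step count: 9. Longest linear sequence: 9 (1 to 19).

**Step 6 is the most likely to fail.**
- The oxidised bis-enolate can fragment at the weak hexasubstituted C3–C4 bond. This only returns 14, which can be put through the reduction and oxidation again, because 16 is not reduced under these conditions.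
- The aryl ester enolates can lose aryloxide if the flask warms before the iodine is in.
- The first bond could form between the α-carbons instead. That would be harmless, since the oxidative closure then makes C3–C4 and leads to the same 16.
- The fallback sets out from 14 and comes back at 16. The cold solution of 15 is run into AcOH/THF at −78 °C instead of being oxidised. This gives the eleven-membered meso hydrodimer naphthalene-1,8-diyl (3R,4S)-3,4-dimethyl-3,4-bis(4-methoxy-3-methyl-2-oxo-2H-pyran-6-yl)hexanedioate F1, which can be isolated and its configuration checked.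
- LiN(SiMe3)2 with Me3SiCl already present (THF, −78 °C) converts it into the neutral bis(trimethylsilyl ketene acetal) F2, which cannot expel aryloxide.
- TiCl4 (2 equiv, CH2Cl2, −78 °C) then couples the two ketene acetal carbons. This is the known oxidative coupling of ketene silyl acetals to succinates, and here it runs inside a titanium chelate rather than through free enolates. It gives 16.

**Step 9 is next.** The anhydride carbonyls sit beside quaternary carbons, so the reaction may be slow at −55 °C, and the sense of induction is inferred from simpler anhydrides.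
- The fallback sets out from 17 and comes back at 19. MeI and K2CO3 in DMF give the meso diester dimethyl (1R,2S,3R,4S)-3,4-dimethyl-3,4-bis(4-methoxy-3-methyl-2-oxo-2H-pyran-6-yl)cyclobutane-1,2-dicarboxylate F3.
- Pig liver esterase (pH 7 phosphate buffer/DMSO 9:1, 25 °C, pH-stat) hydrolyses one enantiotopic ester.
- The parent dimethyl cis-cyclobutane-1,2-dicarboxylate is cut at the ester that corresponds to C1 of 19, so the same enantiomer is expected.

**Step 3 is third.** A secondary carbanion must meet a glyoxylate that polymerises easily, and the E1cB step may give E/Z mixtures.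
- The fallback sets out from 6 and comes back at 11. SeO2 in dioxane (150 °C, sealed tube) oxidises the activated methylene to 6-acetyl-4-methoxy-3-methyl-2H-pyran-2-one F4.
- A Horner–Wadsworth–Emmons olefination with (EtO)2P(O)CH2CO2Et and NaH in THF then gives 11, with the E isomer favoured and separable from the Z isomer.

## Further compounds

F1 | step 6 | naphthalene-1,8-diyl (3R,4S)-3,4-dimethyl-3,4-bis(4-methoxy-3-methyl-2-oxo-2H-pyran-6-yl)hexanedioate (meso, eleven-membered ring) | O=C1C[C@@](C)(c2cc(OC)c(C)c(=O)o2)[C@@](C)(c2cc(OC)c(C)c(=O)o2)CC(=O)Oc2cccc3cccc(O1)c23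
F2 | step 6 | bis(trimethylsilyl ketene acetal) of F1 | C[Si](C)(C)OC1=C[C@@](C)(c2cc(OC)c(C)c(=O)o2)[C@@](C)(c2cc(OC)c(C)c(=O)o2)C=C(O[Si](C)(C)C)Oc2cccc3cccc(O1)c23
F3 | step 9 | dimethyl (1R,2S,3R,4S)-3,4-dimethyl-3,4-bis(4-methoxy-3-methyl-2-oxo-2H-pyran-6-yl)cyclobutane-1,2-dicarboxylate (meso) | COC(=O)[C@@H]1[C@H](C(=O)OC)[C@@](C)(c2cc(OC)c(C)c(=O)o2)[C@@]1(C)c1cc(OC)c(C)c(=O)o1
F4 | step 3 | 6-acetyl-4-methoxy-3-methyl-2H-pyran-2-one | CC(=O)c1cc(OC)c(C)c(=O)o1
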